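## Retrosynthetic overview

1. The target is 17-(3,5-dihydroxyphenyl)heptadecan-2-one (achiral): a resorcinol ring, a C2 ketone, and the unbranched fifteen-carbon chain C3-C17 between them.
2. Feature used: C3-C17 counts as 1 + 12 + 2. C3 is the vinyl CH next to the carbonyl of methyl vinyl ketone, C4-C15 are the twelve ring carbons of cyclododecene, and C16-C17 are the CH and ArCH2 of an allyl group on the arene.
3. O-Demethylation and hydrogenation lead back to the C3=C4/C15=C16 dienone. Cutting both alkenes at once by metathesis gives the three olefins, with ethene as the only co-product.
4. The allylarene is cut at the aryl-CH2 bond to 3,5-dimethoxyphenylmagnesium bromide and allyl bromide.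
5. No ring is formed: the benzene ring is bought, and the twelve-membered carbocycle is opened, not made.

Key step: step 2

Assumption: commercial cyclododecene is a cis/trans mixture and both isomers open to the same acyclic chain, so it is used as bought; the ruthenium alkylidenes of the catalytic cycle are forms of the catalyst, present only at catalyst level, and are described in the Why line without compound numbers.

## Route

Step 1
Reactants: 1 1-bromo-3,5-dimethoxybenzene; 2 allyl bromide (3-bromoprop-1-ene)
Product: 4 1-allyl-3,5-dimethoxybenzene, via 3,5-dimethoxyphenylmagnesium bromide 3 (not isolated)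
Conditions: Mg turnings (1.2 equiv, iodine crystal), THF, reflux; then 2 (1.3 equiv), 0 °C to rt; aq NH4Cl; distillation
Reagents that add atoms: magnesium, [Mg] (held only in intermediate 3)
Why: Grignard formation followed by allylation of the arylmagnesium bromide with the very reactive allylic bromide is a standard route to allylarenes, direct and allylic-shift attack give the same product because the allyl unit is unsubstituted, and the near-neutral work-up leaves the double bond out of conjugation.

Step 2
Reactants: 4 1-allyl-3,5-dimethoxybenzene; 5 cyclododecene (cis/trans mixture); 6 methyl vinyl ketone (freshly distilled)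
Product: 7 (3E,15E)-17-(3,5-dimethoxyphenyl)heptadeca-3,15-dien-2-one
Conditions: 4 (4 equiv), 5 (1 equiv), second-generation Hoveyda-Grubbs catalyst (H2IMes)Cl2Ru(=CH-C6H4-2-OiPr) (3 mol% in two portions), 1,4-benzoquinone (10 mol%), CH2Cl2 (0.25 M in 5), 40 °C, argon sparge; 6 (2 equiv) by syringe pump over 6 h; ethyl vinyl ether quench; SiO2
Reagents that add atoms: none
Why: Proposed new method: the catalyst takes up the ArCH2CH= unit of 4 (Ar = 3,5-dimethoxyphenyl, ethene leaves), this alkylidene Ru=CHCH2Ar adds [2+2] to the C=C bond of 5, cycloreversion of the ruthenacyclobutane lays out the open chain Ru=CH(CH2)10CH=CHCH2Ar (C15=C16 formed), and a second [2+2]/cycloreversion with 6, oriented so that the acyl-bearing CH joins the chain, releases the C3=C4 enone of 7 and Ru=CH2, which reloads with 4. The closest known reaction types are ring-opening cross-metathesis of cyclooctene or cyclododecene with acrylates and enones, which puts the same cap on both ends, and cross-metathesis of terminal alkenes with methyl vinyl ketone; selective unlike capping of one opened, weakly strained ring by two partners in one flask has not been shown. As 5 is only mildly strained, the reaction is pulled by loss of ethene and by formation of the conjugated enone, whose electron-poor C=C bond hardly re-enters metathesis. The step needs one aryl cap and one enone cap per C12 unit, and this rests on the different metathesis behaviour of the partners: 6 does not self-couple and caps irreversibly, whereas every purely hydrocarbon C=C bond (aryl-capped ends, self-coupled 4, ring-to-ring links) keeps exchanging and can be corrected. Hence 6 is the partner that is added slowly and kept short (about one third of all exchangeable chain termini) while 4 is in excess, since opening of the weakly strained internal alkene is slower than direct coupling of the two terminal olefins and any surplus of 6 would also strip the aryl cap from 7; if no kinetic bias helps, end-group statistics set the ceiling per pass and the recovered hydrocarbon fraction is resubmitted. No ring closes and no stereocentre forms, both alkenes should be mainly E but their geometry is erased in step 3, and 1,4-benzoquinone suppresses ruthenium-hydride alkene migration, which would change the chain length.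

Step 3
Reactants: 7 (3E,15E)-17-(3,5-dimethoxyphenyl)heptadeca-3,15-dien-2-one
Product: 8 17-(3,5-dimethoxyphenyl)heptadecan-2-one
Conditions: H2 (1 atm), 10% Pd/C, EtOAc, rt
Reagents that add atoms: none
Why: Heterogeneous catalytic hydrogenation over palladium on carbon saturates the disubstituted alkene and the enone C=C bond much faster than it touches an aliphatic ketone, an aryl methyl ether or the arene, so all alkene isomers converge on one saturated chain.

Step 4
Reactants: 8 17-(3,5-dimethoxyphenyl)heptadecan-2-one
Product: 10 hansfordiol B [17-(3,5-dihydroxyphenyl)heptadecan-2-one], via bis(dibromoboryloxy)arene 9 (not isolated)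
Conditions: BBr3 (4 equiv), CH2Cl2, -78 °C to rt; ice-water
Reagents that add atoms: boron tribromide, BrB(Br)Br (boron and bromine are held only in intermediate 9)
Why: In this Lewis-acid aryl methyl ether cleavage each ether oxygen binds boron and bromide attacks the methyl carbon, the extra equivalents cover reversible complexation of the remote ketone, and hydrolysis of the aryloxyboranes frees both phenols and the unchanged carbonyl group.

## Compound list

1 | 1-bromo-3,5-dimethoxybenzene | COc1cc(Br)cc(OC)c1 | starting material
2 | allyl bromide (3-bromoprop-1-ene) | C=CCBr | starting material
3 | 3,5-dimethoxyphenylmagnesium bromide | COc1cc([Mg]Br)cc(OC)c1 | intermediate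
4 | 1-allyl-3,5-dimethoxybenzene | C=CCc1cc(OC)cc(OC)c1 | intermediate
5 | cyclododecene (cis/trans mixture) | C1=CCCCCCCCCCC1 | starting material
6 | methyl vinyl ketone (but-3-en-2-one) | C=CC(C)=O | starting material
7 | (3E,15E)-17-(3,5-dimethoxyphenyl)heptadeca-3,15-dien-2-one (any Z isomer at C15=C16 is carried along) | COc1cc(C/C=C/CCCCCCCCCC/C=C/C(C)=O)cc(OC)c1 | intermediate
8 | 17-(3,5-dimethoxyphenyl)heptadecan-2-one | CC(=O)CCCCCCCCCCCCCCCc1cc(OC)cc(OC)c1 | intermediate
9 | 17-[3,5-bis(dibromoboryloxy)phenyl]heptadecan-2-one | CC(=O)CCCCCCCCCCCCCCCc1cc(OB(Br)Br)cc(OB(Br)Br)c1 | intermediate
10 | hansfordiol B, 17-(3,5-dihydroxyphenyl)heptadecan-2-one (no stereocentre) | CC(=O)CCCCCCCCCCCCCCCc1cc(O)cc(O)c1 | target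

## Step count and risks

Total step count: 4. Longest linear sequence: 4 steps (1 to 4 to 7 to 8 to 10).

**Step 2 (proposed new method).**
- Risk: the end caps may scramble (double enone capping, double aryl capping). The two acyclic partners may couple directly, rings may link to rings, the weakly strained ring may open slowly, and alkenes may migrate. Together these may leave only a modest share of hetero-capped chain that is laborious to purify.
- Fallback (known two-component cross-metathesis only, no ring opening): it sets out from 6. Compound 6 is coupled with an excess of commercial tetradeca-1,13-diene F1, the open-chain C14 equivalent of 5 that already carries both =CH2 termini; the excess is recovered. The second-generation Hoveyda-Grubbs catalyst in CH2Cl2 at 40 °C should give (E)-hexadeca-3,15-dien-2-one F2. After purification, the remaining vinyl group of F2 is cross-metathesised with an excess of 4 under the same catalyst. Here the enone end is a spectator and self-coupled allylarene remains a competent partner. The sequence comes back to the route at 7.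

**Step 4.**
- Risk: the Lewis acid, or HBr at the quench, may activate the methyl ketone. This could cause aldol-type self-condensation or alkylation of the electron-rich resorcinol ring. The reaction may also stall after the first ether cleavage.
- Fallback (benzyl in place of methyl, no Lewis acid anywhere): it sets out from 2. Commercial 5-bromobenzene-1,3-diol F3 is O-benzylated (BnBr, K2CO3, DMF) to 1,3-bis(benzyloxy)-5-bromobenzene F4. Mg in THF converts this into [3,5-bis(benzyloxy)phenyl]magnesium bromide F5, which is allylated with 2 to 1-allyl-3,5-bis(benzyloxy)benzene F6. F6 takes the place of 4 in the metathesis with 5 and 6 and should give (3E,15E)-17-[3,5-bis(benzyloxy)phenyl]heptadeca-3,15-dien-2-one F7. A single hydrogenation over Pd/C (H2, EtOAc/EtOH, rt) then saturates both alkenes and hydrogenolyses both benzyl ethers, coming back to the route at 10.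

**Step 1.**
- Risk: magnesium may insert slowly or incompletely into the electron-rich aryl bromide, and either partner may undergo Wurtz-type homocoupling. The allyl double bond may also migrate into conjugation with the ring, which would shorten the chain built in step 2.
- Fallback (polarity reversed, palladium catalysis): it sets out from 1. Compound 1 undergoes Suzuki-Miyaura allylation with allylboronic acid pinacol ester (Pd(PPh3)4, CsF, THF, reflux) and comes back to the route at 4. No new compound lies on the way.

## Further compounds

F1 | step 2 | tetradeca-1,13-diene (purchased) | C=CCCCCCCCCCCCC=C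
F2 | step 2 | (E)-hexadeca-3,15-dien-2-one | CC(=O)/C=C/CCCCCCCCCCC=C
F3 | step 4 | 5-bromobenzene-1,3-diol (purchased) | Oc1cc(O)cc(Br)c1
F4 | step 4 | 1,3-bis(benzyloxy)-5-bromobenzene | Brc1cc(OCc2ccccc2)cc(OCc2ccccc2)c1
F5 | step 4 | [3,5-bis(benzyloxy)phenyl]magnesium bromide | Br[Mg]c1cc(OCc2ccccc2)cc(OCc2ccccc2)c1
F6 | step 4 | 1-allyl-3,5-bis(benzyloxy)benzene | C=CCc1cc(OCc2ccccc2)cc(OCc2ccccc2)c1
F7 | step 4 | (3E,15E)-17-[3,5-bis(benzyloxy)phenyl]heptadeca-3,15-dien-2-one | CC(=O)/C=C/CCCCCCCCCC/C=C/Cc1cc(OCc2ccccc2)cc(OCc2ccccc2)c1
F0 | step 1 | none | none
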